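The earlier runs and the new flask were generated by integration from invented constants.

At 80.0 min, the last reading of the two earlier runs, Tuesday's run showed 10.4 % of target with 0.75 mM of free catalyst and Sunday's run 12.6 % with 1.1 mM, and I built my estimate from that pair.

| flask | starting material | reagent | free catalyst | second catalyst | remark |
|---|---|---|---|---|---|
| Tuesday's | 0.30 M | 0.60 M | 0.75 mM | 4.2 mM | run made earlier |
| Sunday's | 0.30 M | 0.60 M | 1.1 mM | 4.2 mM | run made earlier |
| flask | 0.30 M | 0.600 M | 1.5 mM | 4.2 mM |  |

| run | time / min | target / % |
|---|---|---|
| Tuesday's | 10.0 | 0.8 |
| Tuesday's | 25.0 | 3.1 |
| Tuesday's | 50.0 | 6.3 |
| Tuesday's | 80.0 | 10.4 |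
| Sunday's | 20.0 | 2.5 |
| Sunday's | 40.0 | 7.1 |
| Sunday's | 50.0 | 8.8 |
| Sunday's | 80.0 | 12.6 |

(standard deviation of a reading: 0.3 percentage points)

1. factor on the rate of making target when 30 % of the starting material are converted if free catalyst is charged twice over
2. factor on the rate when 30 % of the starting material are converted if free catalyst is charged at 8.0 mM instead

- "the catalyst" is free catalyst with its forms; second catalyst is a second catalyst
- what has left starting material counts as converted, also if it is not yet product

1. I started from the main step alone, a rate proportional to [free catalyst], which means order one and factors of 2 for the doubling and 5.33 for 8.0 mM.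

2. I then added a later step that makes target from an intermediate, with [second catalyst] held at 4.2 mM, and I supposed that more free catalyst reaches a set conversion sooner, while the rate of making target follows [intermediate], so I expected an order below one. The logarithm of the ratio of the two last readings over the logarithm of the ratio of the charges gave 0.501, a value read from scattered amounts of target and not from rates; I used this number, the apparent order in free catalyst, with the other charges fixed, to turn a ratio of charges into an estimated factor on the rate, here 1.42 and 2.31.

3. For the rest I looked at the later readings: from 50.0 min to 80.0 min Tuesday's run gained 4.1 percentage points and Sunday's run 3.8 points, equal within a scatter of 0.3 points, which I read as an order falling as those runs went on, and I took my two factors as the high side.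

4. The forecast gave 1.1 (0.85 to 1.7) and 1.2 (0.8 to 3), lower than my factors, and its author wrote of the conversion asked about: “expect little gain from more free catalyst”.

The simulation gave 1.24 for the doubling and 1.42 for 8.0 mM.

    starting material + free catalyst ⇌ free catalyst + intermediate (K = 1.88, k = 16.9 L mol⁻¹ min⁻¹)
    reagent + second catalyst + intermediate → second catalyst + target (k = 5.08 L² mol⁻² min⁻¹)
    intermediate → side product (k = 0.0349 min⁻¹)
    free catalyst → spent catalyst (k = 0.0110 min⁻¹)

The apparent order thus came to 0.315 for the doubling of this flask and 0.211 for the second flask at 8.0 mM, both lower than the 0.501 I had read, so my factors were too high; the forecast was right for the doubling and low by a factor of 1.18 at 8.0 mM. Target is made from intermediate, which also passes into side product, and the run of this flask without that passing gave a rate of making target at 30 % conversion 1.34 times the actual one.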